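**Plan**
- Retrosynthesis: after the four MOM ethers are removed, ring C is cut at three bonds at once (O1–C8a, C4–C4a and O1–C2), giving a ring A aryne across C4a–C8a and an arylpropiolic acid that carries ring B.
- Enabling feature: C4a and C8a are neighbouring ring A carbons with unlike neighbours, the oxygen-bearing C5 beside C4a and the benzyl-bearing C8 beside C8a. The C4a–C8a aryne is therefore polarized to take the carboxylate oxygen at C8a and the acyl carbon at C4a.
- The aryne precursor (SiMe3 at C4a, OTf at C8a) is cut at the C8–CH2 bond (aldehyde plus aryl Grignard, then C–O hydrogenolysis) and at C4a–Si (carbamate-directed lithiation).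
- Forward: ring A (from 2,4,6-trihydroxybenzaldehyde) receives the 4-oxygenated benzyl ring, then silicon and triflate. The ring B propiolic acid comes from isovanillin. The two halves are joined, ring C forms last, and the product is deprotected.
- Stereochemistry: the target has no stereocentre. The only one on the route (a racemic carbinol) is erased by hydrogenolysis.

Key step: step 11

Remark: flavone numbering (O1, C2–C8a; rings A, B, C) is used for positions throughout. 2,4,6-Trihydroxybenzaldehyde is taken as the commercial entry to ring A, because one ortho hydroxyl stays free on bis-MOM protection and later becomes the triflate oxygen at C8a.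

**Step 1**
Reactants: 1 2,4,6-trihydroxybenzaldehyde
Product: 2 2-hydroxy-4,6-bis(methoxymethoxy)benzaldehyde
Conditions: MOMCl (2.2 equiv), i-Pr2NEt, CH2Cl2, 0 °C to rt
Reagents that add atoms: chloromethyl methyl ether, COCCl
Why: Williamson-type O-alkylation with the α-chloro ether should stop at the bis-ether, because the remaining ortho hydroxyl is hydrogen-bonded to the formyl oxygen and is much less nucleophilic.

**Step 2**
Reactants: 3 4-bromophenol
Product: 4 1-bromo-4-(methoxymethoxy)benzene
Conditions: MOMCl, i-Pr2NEt, CH2Cl2, 0 °C to rt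
Reagents that add atoms: chloromethyl methyl ether, COCCl
Why: Williamson-type MOM protection of a simple phenol gives an aryl bromide suited to Grignard formation.

**Step 3**
Reactants: 4 1-bromo-4-(methoxymethoxy)benzene; 2 2-hydroxy-4,6-bis(methoxymethoxy)benzaldehyde
Product: 6 2-{hydroxy[4-(methoxymethoxy)phenyl]methyl}-3,5-bis(methoxymethoxy)phenol (racemic), via Grignard reagent 5 (not isolated)
Conditions: 4 (2.4 equiv), Mg, THF, 40 °C; then 2, THF, 0 °C to rt; aq. NH4Cl
Reagents that add atoms: none
Why: Grignard 1,2-addition to an aldehyde, in which the first equivalent only deprotonates the phenol and the chelated magnesium phenoxide still accepts a second equivalent at the formyl carbon, giving a racemic diarylmethanol whose stereocentre is of no consequence.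

**Step 4**
Reactants: 6 2-{hydroxy[4-(methoxymethoxy)phenyl]methyl}-3,5-bis(methoxymethoxy)phenol
Product: 7 3,5-bis(methoxymethoxy)-2-[4-(methoxymethoxy)benzyl]phenol
Conditions: H2 (1 atm), Pd/C, EtOAc–MeOH, rt
Reagents that add atoms: none
Why: Hydrogenolysis of a doubly benzylic C–O bond activated by ortho and para oxygen donors should proceed over Pd/C under neutral conditions, which spare the MOM acetals and remove the only stereocentre of the route.

**Step 5**
Reactants: 7 3,5-bis(methoxymethoxy)-2-[4-(methoxymethoxy)benzyl]phenol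
Product: 8 3,5-bis(methoxymethoxy)-2-[4-(methoxymethoxy)benzyl]phenyl N-isopropylcarbamate
Conditions: i-PrNCO, Et3N (cat.), CH2Cl2, rt
Reagents that add atoms: isopropyl isocyanate, CC(C)N=C=O
Why: Amine-catalysed addition of the phenol to the isocyanate gives an N–H carbamate, which is a strong ortho-directing group and can later be removed by mild base through E1cB elimination.

**Step 6**
Reactants: 8 3,5-bis(methoxymethoxy)-2-[4-(methoxymethoxy)benzyl]phenyl N-isopropylcarbamate
Product: 12 3,5-bis(methoxymethoxy)-2-[4-(methoxymethoxy)benzyl]-6-(trimethylsilyl)phenyl N-isopropylcarbamate, via N-silyl carbamate 9 (not isolated), via aryllithium 10 (not isolated), via N-silyl C-silyl carbamate 11 (not isolated)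
Conditions: TBSOTf, TMEDA, Et2O, 0 °C to rt; n-BuLi, TMEDA, −78 °C; TMSCl, −78 °C to rt; aq. NH4Cl
Reagents that add atoms: chlorotrimethylsilane, C[Si](C)(C)Cl
Why: Directed ortho-metalation, in which the carbamate (made tertiary in the flask by N-silylation) and the neighbouring OMOM group jointly steer n-BuLi to the ring carbon between them (the future C4a) rather than to the carbon between two OMOM groups; TMSCl traps the aryllithium and the N–Si bond is hydrolysed on work-up.

**Step 7**
Reactants: 12 3,5-bis(methoxymethoxy)-2-[4-(methoxymethoxy)benzyl]-6-(trimethylsilyl)phenyl N-isopropylcarbamate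
Product: 14 3,5-bis(methoxymethoxy)-2-[4-(methoxymethoxy)benzyl]-6-(trimethylsilyl)phenyl trifluoromethanesulfonate, via silylphenol 13 (not isolated)
Conditions: DBU, Et2NH, MeCN, 40 °C; then PhNTf2, rt to 40 °C
Reagents that add atoms: N-phenylbis(trifluoromethanesulfonimide), O=S(=O)(N(c1ccccc1)S(=O)(=O)C(F)(F)F)C(F)(F)F
Why: DBU removes the carbamate N–H and E1cB loss of isopropyl isocyanate (scavenged by Et2NH) frees the hindered silylphenoxide, which is triflated in the same flask by PhNTf2 under conditions that spare the C–Si bond and the acetals.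

**Step 8**
Reactants: 15 isovanillin (3-hydroxy-4-methoxybenzaldehyde)
Product: 16 4-methoxy-3-(methoxymethoxy)benzaldehyde
Conditions: MOMCl, i-Pr2NEt, CH2Cl2, 0 °C to rt
Reagents that add atoms: chloromethyl methyl ether, COCCl
Why: Williamson-type MOM protection of the single phenol, so that all four phenolic oxygens of the final flavone carry the same acid-labile group.

**Step 9**
Reactants: 16 4-methoxy-3-(methoxymethoxy)benzaldehyde
Product: 17 4-(2,2-dibromovinyl)-1-methoxy-2-(methoxymethoxy)benzene
Conditions: CBr4, PPh3, CH2Cl2, 0 °C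
Reagents that add atoms: carbon tetrabromide, BrC(Br)(Br)Br
Why: Corey–Fuchs dibromo-olefination, a Wittig reaction of the ylide Ph3P=CBr2 with the aldehyde under non-acidic conditions that the MOM ether tolerates.

**Step 10**
Reactants: 17 4-(2,2-dibromovinyl)-1-methoxy-2-(methoxymethoxy)benzene
Product: 19 3-[4-methoxy-3-(methoxymethoxy)phenyl]propiolic acid, via lithium acetylide 18 (not isolated)
Conditions: n-BuLi (2.1 equiv), THF, −78 °C; CO2, −78 to 0 °C; cold dilute HCl to pH 3
Reagents that add atoms: carbon dioxide, O=C=O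
Why: Second stage of the Corey–Fuchs sequence, in which n-BuLi effects elimination and bromine–lithium exchange to the lithium acetylide; CO2 carboxylates it, and brief cold acidification frees the acid without harming the MOM ether.

**Step 11**
Reactants: 14 3,5-bis(methoxymethoxy)-2-[4-(methoxymethoxy)benzyl]-6-(trimethylsilyl)phenyl trifluoromethanesulfonate; 19 3-[4-methoxy-3-(methoxymethoxy)phenyl]propiolic acid
Product: 22 5,7-bis(methoxymethoxy)-8-[4-(methoxymethoxy)benzyl]-2-[4-methoxy-3-(methoxymethoxy)phenyl]-4H-chromen-4-one, via aryne 20 (not isolated), via hydroxyaryl ynone 21 (not isolated)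
Conditions: CsF (4 equiv), THF, 125 °C, sealed tube
Reagents that add atoms: none
Why: Fluoride attacks silicon in 14 and triflate leaves to give aryne 20; the carboxylate of 19 adds through oxygen at C8a, the C4a aryl anion attacks the ester carbonyl to form a four-membered alkoxide that opens to the ortho-acyl phenoxide (21 as its anion), and this phenoxide adds to the β-carbon of the aryl ynone before C3 is protonated. The closest known reaction type is the fluoride-induced insertion of arynes into the C–O bond of carboxylic acids, which gives ortho-hydroxyaryl ketones and, with 3-arylpropiolic acids, flavones directly. Ring C closes by 6-endo-dig oxa-Michael addition, and the 5-exo-dig mode leading to an aurone is disfavoured because the ynone is polarized for attack at the aryl-bearing β-carbon. No stereocentre is formed. The step needs regioselective addition to the unsymmetrical aryne, and the C5 OMOM group secures it: its inductive pull distorts the aryne so that C8a is the more electrophilic terminus and the charge developing at C4a sits beside the oxygen-bearing carbon, which should outweigh the steric bias of the C8 benzyl and the weaker electronic bias of the C7 OMOM group. THF at 125 °C keeps proton sources scarce, so acyl transfer should outrun protonation of the C4a anion to a simple aryl ester.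

**Step 12**
Reactants: 22 5,7-bis(methoxymethoxy)-8-[4-(methoxymethoxy)benzyl]-2-[4-methoxy-3-(methoxymethoxy)phenyl]-4H-chromen-4-one
Product: 23 5,7-dihydroxy-8-(4-hydroxybenzyl)-2-(3-hydroxy-4-methoxyphenyl)-4H-chromen-4-one (CNP0159308.0)
Conditions: 3 M aq. HCl, MeOH, 50 °C
Reagents that add atoms: none
Why: Acid-catalysed methanolysis of the four aryl MOM acetals should be complete under dilute, warm conditions that are far milder than the hot concentrated acid needed to open ring C and move the benzyl group from C8 to C6 (Wessely–Moser rearrangement), and the 4'-methyl ether is untouched.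

**Compound list**
1 | 2,4,6-trihydroxybenzaldehyde | O=Cc1c(O)cc(O)cc1O | starting material
2 | 2-hydroxy-4,6-bis(methoxymethoxy)benzaldehyde | O=Cc1c(O)cc(OCOC)cc1OCOC | intermediate
3 | 4-bromophenol | Oc1ccc(Br)cc1 | starting material
4 | 1-bromo-4-(methoxymethoxy)benzene | COCOc1ccc(Br)cc1 | intermediate
5 | [4-(methoxymethoxy)phenyl]magnesium bromide (not isolated) | COCOc1ccc([Mg]Br)cc1 | intermediate
6 | 2-{hydroxy[4-(methoxymethoxy)phenyl]methyl}-3,5-bis(methoxymethoxy)phenol (racemic) | OC(c1ccc(OCOC)cc1)c1c(O)cc(OCOC)cc1OCOC | intermediate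
7 | 3,5-bis(methoxymethoxy)-2-[4-(methoxymethoxy)benzyl]phenol | Oc1cc(OCOC)cc(OCOC)c1Cc1ccc(OCOC)cc1 | intermediate
8 | 3,5-bis(methoxymethoxy)-2-[4-(methoxymethoxy)benzyl]phenyl N-isopropylcarbamate | CC(C)NC(=O)Oc1cc(OCOC)cc(OCOC)c1Cc1ccc(OCOC)cc1 | intermediate
9 | 3,5-bis(methoxymethoxy)-2-[4-(methoxymethoxy)benzyl]phenyl N-(tert-butyldimethylsilyl)-N-isopropylcarbamate (not isolated) | CC(C)N([Si](C)(C)C(C)(C)C)C(=O)Oc1cc(OCOC)cc(OCOC)c1Cc1ccc(OCOC)cc1 | intermediate
10 | 6-lithio derivative of 9, lithium at the carbon between the carbamate oxygen and OMOM (not isolated) | CC(C)N([Si](C)(C)C(C)(C)C)C(=O)Oc1c([Li])c(OCOC)cc(OCOC)c1Cc1ccc(OCOC)cc1 | intermediate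
11 | 3,5-bis(methoxymethoxy)-2-[4-(methoxymethoxy)benzyl]-6-(trimethylsilyl)phenyl N-(tert-butyldimethylsilyl)-N-isopropylcarbamate (not isolated) | CC(C)N([Si](C)(C)C(C)(C)C)C(=O)Oc1c([Si](C)(C)C)c(OCOC)cc(OCOC)c1Cc1ccc(OCOC)cc1 | intermediate
12 | 3,5-bis(methoxymethoxy)-2-[4-(methoxymethoxy)benzyl]-6-(trimethylsilyl)phenyl N-isopropylcarbamate | CC(C)NC(=O)Oc1c([Si](C)(C)C)c(OCOC)cc(OCOC)c1Cc1ccc(OCOC)cc1 | intermediate
13 | 3,5-bis(methoxymethoxy)-2-[4-(methoxymethoxy)benzyl]-6-(trimethylsilyl)phenol (not isolated) | Oc1c([Si](C)(C)C)c(OCOC)cc(OCOC)c1Cc1ccc(OCOC)cc1 | intermediate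
14 | 3,5-bis(methoxymethoxy)-2-[4-(methoxymethoxy)benzyl]-6-(trimethylsilyl)phenyl trifluoromethanesulfonate | C[Si](C)(C)c1c(OCOC)cc(OCOC)c(Cc2ccc(OCOC)cc2)c1OS(=O)(=O)C(F)(F)F | intermediate
15 | isovanillin (3-hydroxy-4-methoxybenzaldehyde) | COc1ccc(C=O)cc1O | starting material
16 | 4-methoxy-3-(methoxymethoxy)benzaldehyde | COCOc1cc(C=O)ccc1OC | intermediate
17 | 4-(2,2-dibromovinyl)-1-methoxy-2-(methoxymethoxy)benzene | COCOc1cc(C=C(Br)Br)ccc1OC | intermediate
18 | lithium [4-methoxy-3-(methoxymethoxy)phenyl]acetylide (not isolated) | COCOc1cc(C#C[Li])ccc1OC | intermediate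
19 | 3-[4-methoxy-3-(methoxymethoxy)phenyl]propiolic acid | OC(=O)C#Cc1ccc(OC)c(OCOC)c1 | intermediate
20 | 3,5-bis(methoxymethoxy)-6-[4-(methoxymethoxy)benzyl]benzyne, the C4a–C8a aryne (not isolated) | COCOC1=CC(OCOC)=C(Cc2ccc(OCOC)cc2)C#C1 | intermediate
21 | 1-{2-hydroxy-4,6-bis(methoxymethoxy)-3-[4-(methoxymethoxy)benzyl]phenyl}-3-[4-methoxy-3-(methoxymethoxy)phenyl]prop-2-yn-1-one, formed as its phenoxide (not isolated) | COCOc1cc(OCOC)c(Cc2ccc(OCOC)cc2)c(O)c1C(=O)C#Cc1ccc(OC)c(OCOC)c1 | intermediate
22 | 5,7-bis(methoxymethoxy)-8-[4-(methoxymethoxy)benzyl]-2-[4-methoxy-3-(methoxymethoxy)phenyl]-4H-chromen-4-one | COc1ccc(-c2cc(=O)c3c(OCOC)cc(OCOC)c(Cc4ccc(OCOC)cc4)c3o2)cc1OCOC | intermediate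
23 | 5,7-dihydroxy-8-(4-hydroxybenzyl)-2-(3-hydroxy-4-methoxyphenyl)-4H-chromen-4-one (CNP0159308.0) | COc1ccc(-c2cc(=O)c3c(O)cc(O)c(Cc4ccc(O)cc4)c3o2)cc1O | target

**Step count**
Total steps: 12. Longest linear sequence: 8 steps (steps 1, 3, 4, 5, 6, 7, 11, 12).

**Steps most likely to fail**

Step 11 (aryne annulation). Several processes could defeat it:
- protonation of the C4a anion before acyl transfer, which stops at O-arylation;
- erosion of the regioselectivity of carboxylate addition by the C8 benzyl group;
- thermal decarboxylation of the propiolate;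
- 5-exo closure of the phenoxide.

Fallback: the C4–C4a bond would be made by directed metalation, and ring C closed by the same phenoxide addition. Acid 19 is converted (MeNHOMe·HCl, EDC, i-Pr2NEt, CH2Cl2) into N-methoxy-N-methyl-3-[4-methoxy-3-(methoxymethoxy)phenyl]propiolamide F1. Carbamate 8 is N-silylated and lithiated as in step 6 (to 10) and quenched with F1 at −78 °C. This should give 3,5-bis(methoxymethoxy)-2-[4-(methoxymethoxy)benzyl]-6-{3-[4-methoxy-3-(methoxymethoxy)phenyl]propioloyl}phenyl N-(tert-butyldimethylsilyl)-N-isopropylcarbamate F2. Aqueous work-up removes the N-silyl group to give 3,5-bis(methoxymethoxy)-2-[4-(methoxymethoxy)benzyl]-6-{3-[4-methoxy-3-(methoxymethoxy)phenyl]propioloyl}phenyl N-isopropylcarbamate F3. K2CO3 in MeOH at rt should then cleave the carbamate, and the freed phenoxide (the anion of 21) closes ring C with the C5 oxygen still protected, so no regiochemical ambiguity arises. The fallback sets out from 8 and 19 and rejoins the route at 22.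

Step 6 (directed silylation). The silyl triflate used for N-silylation may cleave MOM acetals, and deprotonation may stray to the diarylmethane CH2 (lateral metalation) or to the ring carbon between the two OMOM groups.

Fallback: silicon would be brought in through a halogen. Phenol 7 is brominated ortho to the hydroxyl (NBS, i-Pr2NH cat., CH2Cl2, −78 to 0 °C) to give 2-bromo-3,5-bis(methoxymethoxy)-6-[4-(methoxymethoxy)benzyl]phenol F4. O-Silylation (HMDS, THF, 60 °C) gives {2-bromo-3,5-bis(methoxymethoxy)-6-[4-(methoxymethoxy)benzyl]phenoxy}trimethylsilane F5. n-BuLi (THF, −78 °C) then induces bromine–lithium exchange and a 1,3 oxygen-to-carbon silyl shift (retro-Brook rearrangement). The fallback sets out from 7 and rejoins the route at 13, formed as its lithium phenoxide and triflated in the same flask (PhNTf2) to 14.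

Step 4 (hydrogenolysis). C–O cleavage may be incomplete under the neutral conditions that the MOM groups require, or the carbinol may ionise on the catalyst and self-condense.

Fallback: the oxygen would be removed by hydride addition to an ortho-quinone methide. Carbinol 6 is acylated at the phenol (ClCO2Et, Et3N, THF, 0 °C) to give ethyl 2-{hydroxy[4-(methoxymethoxy)phenyl]methyl}-3,5-bis(methoxymethoxy)phenyl carbonate F6. NaBH4 in THF–H2O (0 °C to rt) should induce carbonate transfer to the benzylic oxygen and 1,4-elimination to 3,5-bis(methoxymethoxy)-6-[4-(methoxymethoxy)benzylidene]cyclohexa-2,4-dien-1-one F7 (transient, alkene geometry not defined). Borohydride reduces F7 by conjugate addition. The fallback sets out from 6 and rejoins the route at 7.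

**Further compounds**
F1 | step 11 | N-methoxy-N-methyl-3-[4-methoxy-3-(methoxymethoxy)phenyl]propiolamide | CON(C)C(=O)C#Cc1ccc(OC)c(OCOC)c1
F2 | step 11 | 3,5-bis(methoxymethoxy)-2-[4-(methoxymethoxy)benzyl]-6-{3-[4-methoxy-3-(methoxymethoxy)phenyl]propioloyl}phenyl N-(tert-butyldimethylsilyl)-N-isopropylcarbamate | CC(C)N([Si](C)(C)C(C)(C)C)C(=O)Oc1c(C(=O)C#Cc2ccc(OC)c(OCOC)c2)c(OCOC)cc(OCOC)c1Cc1ccc(OCOC)cc1
F3 | step 11 | 3,5-bis(methoxymethoxy)-2-[4-(methoxymethoxy)benzyl]-6-{3-[4-methoxy-3-(methoxymethoxy)phenyl]propioloyl}phenyl N-isopropylcarbamate | CC(C)NC(=O)Oc1c(C(=O)C#Cc2ccc(OC)c(OCOC)c2)c(OCOC)cc(OCOC)c1Cc1ccc(OCOC)cc1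
F4 | step 6 | 2-bromo-3,5-bis(methoxymethoxy)-6-[4-(methoxymethoxy)benzyl]phenol | Oc1c(Br)c(OCOC)cc(OCOC)c1Cc1ccc(OCOC)cc1
F5 | step 6 | {2-bromo-3,5-bis(methoxymethoxy)-6-[4-(methoxymethoxy)benzyl]phenoxy}trimethylsilane | C[Si](C)(C)Oc1c(Br)c(OCOC)cc(OCOC)c1Cc1ccc(OCOC)cc1
F6 | step 4 | ethyl 2-{hydroxy[4-(methoxymethoxy)phenyl]methyl}-3,5-bis(methoxymethoxy)phenyl carbonate (racemic) | CCOC(=O)Oc1cc(OCOC)cc(OCOC)c1C(O)c1ccc(OCOC)cc1
F7 | step 4 | 3,5-bis(methoxymethoxy)-6-[4-(methoxymethoxy)benzylidene]cyclohexa-2,4-dien-1-one (transient, alkene geometry not defined) | O=C1C=C(OCOC)C=C(OCOC)C1=Cc1ccc(OCOC)cc1
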